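## Retrosynthetic overview

1. Vitedoin A ⇐ Weinreb amide (DIBAL) ⇐ O-allyl, 8-bromo dihydronaphthalene amide (one Pd/formate step removes the allyl group and the blocking bromine).
2. Ring B, the only ring built, is closed last through the C4–C4a bond: anodic oxidation of the free guaiacyl phenol to a p-quinone methide, then Friedel–Crafts capture by ring A. This is run on an open-chain (E)-α-arylidene amide so that C3 can direct C4 trans.
3. Open-chain amide ⇐ Weinreb aminolysis of an (E)-α-arylidene-β-benzyl butyrolactone ⇐ HWE of an α-phosphono-β-benzyl lactone with O-allyl-6-bromovanillin (Br blocks the ring position para to OMe).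
4. α-Phosphono lactone ⇐ Cu-catalysed aryl Grignard opening of a cyclopropane-fused phosphonolactone ⇐ (R)-epichlorohydrin + triethyl phosphonoacetate; the epichlorohydrin stereocentre becomes C3.
5. Ring order: cyclopropane/lactone scaffold (both opened again later) → ring B; both aromatic rings are purchased.

Assumption: the target is the trans-(3R,4S) enantiomer encoded by the SMILES, and (R)-epichlorohydrin, 4-bromo-2-methoxyphenol and 6-bromovanillin are catalogue materials.

## Route

Step 1
Reactants: 1, (R)-epichlorohydrin; 2, triethyl phosphonoacetate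
Product: 3, diethyl [(1R,5S)-2-oxo-3-oxabicyclo[3.1.0]hexan-1-yl]phosphonate (same spatial arrangement as the (1S,5R) malonate-derived lactone; the descriptors change because P outranks O)
Conditions: NaOEt (1.1 equiv), EtOH, 0 → 75 °C
Reagents that add atoms: none
Why: Phosphonoacetate version of the malonate–epichlorohydrin annulation (epoxide opening, epoxide relocation by chloride displacement, 3-exo-tet cyclopropanation, lactonisation); the cyclopropane closes by SN2 inversion at the bought stereocentre, which becomes the bridgehead CH and later C3.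

Step 2
Reactants: 3; 4, 4-bromo-2-methoxyphenol
Product: 5, diethyl {(4S)-4-[(4-hydroxy-3-methoxyphenyl)methyl]-2-oxooxolan-3-yl}phosphonate (mixture at C3 of the lactone, which is destroyed in step 4)
Conditions: 4, HMDS, 80 °C, evaporate (transient ArOTMS, not isolated); Mg, LiCl, THF; then CuI (15 mol %), 3, THF, −40 → 0 °C; 1 M HCl work-up
Reagents that add atoms: none (the transient Me3Si group is lost on work-up)
Why: Cu-catalysed homoconjugate (SN2-type) opening of the doubly activated cyclopropane at its unsubstituted CH2; no bond to the bridgehead stereocentre is broken.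

Step 3
Reactants: 6, 6-bromovanillin (2-bromo-4-hydroxy-5-methoxybenzaldehyde)
Product: 7, 4-(allyloxy)-2-bromo-5-methoxybenzaldehyde
Conditions: allyl bromide, K2CO3, DMF, rt
Reagents that add atoms: allyl bromide, C=CCBr
Why: Williamson etherification; the allyl ether keeps the ring-A phenol from being oxidised in step 6 and comes off together with the bromine in step 7.

Step 4
Reactants: 5; 7
Product: 8, (3E,4R)-3-{[4-(allyloxy)-2-bromo-5-methoxyphenyl]methylidene}-4-[(4-hydroxy-3-methoxyphenyl)methyl]oxolan-2-one
Conditions: LiCl (3 equiv), DBU (2.2 equiv), MeCN, 0 °C → rt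
Reagents that add atoms: none
Why: Masamune–Roush Horner–Wadsworth–Emmons olefination, E-selective for α-phosphono lactones with aryl aldehydes; the β-stereocentre is not acidic and is untouched.

Step 5
Reactants: 8
Product: 9, (2E,3R)-2-{[4-(allyloxy)-2-bromo-5-methoxyphenyl]methylidene}-4-(4-hydroxy-3-methoxyphenyl)-3-(hydroxymethyl)-N-methoxy-N-methylbutanamide
Conditions: MeNH(OMe)·HCl (4 equiv), AlMe3 (5 equiv), CH2Cl2, 0 °C → rt; Et3N-buffered silica, used at once
Reagents that add atoms: N,O-dimethylhydroxylamine hydrochloride, CNOC.Cl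
Why: Weinreb aminolysis of the lactone opens the ring, because cyclising the lactone itself would hold the C3–CH2O group pseudo-equatorial and favour the cis isomer; it also gives an acyl group that reduces cleanly to the aldehyde.

Step 6
Reactants: 9
Product: 10, (3R,4S)-8-bromo-4-(4-hydroxy-3-methoxyphenyl)-3-(hydroxymethyl)-N,5-dimethoxy-N-methyl-6-(prop-2-en-1-yloxy)-3,4-dihydronaphthalene-2-carboxamide
Conditions: undivided cell, graphite anode, Pt cathode, n-Bu4NPF6 (0.1 M), HFIP/CH2Cl2 (4:1), 0.02 M, 0 °C, 3 mA cm⁻², 2.1 F mol⁻¹
Reagents that add atoms: none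
Why: Proposed new method: anodic dehydrogenative benzylic C–H/aryl C–H cyclisation, in which the free guaiacyl phenol (the only low-potential site, ring A being an O-allyl bromo-cinnamamide) is oxidised by 2 e⁻/2 H⁺ to a p-quinone methide that HFIP activates for intramolecular Friedel–Crafts attack by the only open ortho carbon of ring A (between the side chain and OMe), forming C4–C4a; in the open-chain substrate C3–CH2OH (A1,2 strain with the amide) and the C4 aryl (peri strain with 5-OMe) both go pseudo-axial on opposite faces, so the bought C3 centre sets C4 as (S), trans; the closest known reactions are DDQ/acid oxidative cyclisation of dibenzylbutyrolactone lignans, quinone-methide cyclisation of 8–8′-coupled ferulates, and anodic benzylic functionalisation of 4-alkylphenols.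

Step 7
Reactants: 10
Product: 11, (3R,4S)-6-hydroxy-4-(4-hydroxy-3-methoxyphenyl)-3-(hydroxymethyl)-N,5-dimethoxy-N-methyl-3,4-dihydronaphthalene-2-carboxamide
Conditions: Pd(PPh3)4 (5 mol %), HCO2H/Et3N, DMF, rt then 80 °C
Reagents that add atoms: none
Why: Pd(0) π-allyl cleavage of the aryl allyl ether (formate as scavenger) and Pd-catalysed formate hydrodebromination in one pot; it is done before the enal exists, and neither stereocentre is touched.

Step 8
Reactants: 11
Product: 12, vitedoin A, (3R,4S)-6-hydroxy-4-(4-hydroxy-3-methoxyphenyl)-3-(hydroxymethyl)-5-methoxy-3,4-dihydronaphthalene-2-carbaldehyde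
Conditions: DIBAL-H (6 equiv), THF, −78 °C; Rochelle salt work-up
Reagents that add atoms: none
Why: Weinreb amide reduction stops at the chelated hemiaminal and releases the conjugated aldehyde on work-up; the extra hydride only deprotonates the three OH groups.

## Compound list

1 | (R)-epichlorohydrin | ClC[C@H]1CO1 | starting material
2 | triethyl phosphonoacetate | CCOC(=O)CP(=O)(OCC)OCC | starting material
3 | diethyl [(1R,5S)-2-oxo-3-oxabicyclo[3.1.0]hexan-1-yl]phosphonate | O=C1OC[C@@H]2C[C@]12P(=O)(OCC)OCC | intermediate
4 | 4-bromo-2-methoxyphenol | COc1cc(Br)ccc1O | starting material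
5 | diethyl {(4S)-4-[(4-hydroxy-3-methoxyphenyl)methyl]-2-oxooxolan-3-yl}phosphonate | O=C1OC[C@H](Cc2ccc(O)c(OC)c2)C1P(=O)(OCC)OCC | intermediate
6 | 6-bromovanillin (2-bromo-4-hydroxy-5-methoxybenzaldehyde) | COc1cc(C=O)c(Br)cc1O | starting material
7 | 4-(allyloxy)-2-bromo-5-methoxybenzaldehyde | C=CCOc1cc(Br)c(C=O)cc1OC | intermediate
8 | (3E,4R)-3-{[4-(allyloxy)-2-bromo-5-methoxyphenyl]methylidene}-4-[(4-hydroxy-3-methoxyphenyl)methyl]oxolan-2-one | O=C1OC[C@H](Cc2ccc(O)c(OC)c2)/C1=C\c1cc(OC)c(OCC=C)cc1Br | intermediate
9 | (2E,3R)-2-{[4-(allyloxy)-2-bromo-5-methoxyphenyl]methylidene}-4-(4-hydroxy-3-methoxyphenyl)-3-(hydroxymethyl)-N-methoxy-N-methylbutanamide | CON(C)C(=O)/C(=C/c1cc(OC)c(OCC=C)cc1Br)[C@H](CO)Cc1ccc(O)c(OC)c1 | intermediate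
10 | (3R,4S)-8-bromo-4-(4-hydroxy-3-methoxyphenyl)-3-(hydroxymethyl)-N,5-dimethoxy-N-methyl-6-(prop-2-en-1-yloxy)-3,4-dihydronaphthalene-2-carboxamide | COc1cc([C@H]2c3c(c(Br)cc(OCC=C)c3OC)C=C(C(=O)N(C)OC)[C@@H]2CO)ccc1O | intermediate
11 | (3R,4S)-6-hydroxy-4-(4-hydroxy-3-methoxyphenyl)-3-(hydroxymethyl)-N,5-dimethoxy-N-methyl-3,4-dihydronaphthalene-2-carboxamide | COc1cc([C@H]2c3c(ccc(O)c3OC)C=C(C(=O)N(C)OC)[C@@H]2CO)ccc1O | intermediate
12 | vitedoin A | COc1cc([C@H]2c3c(ccc(O)c3OC)C=C(C=O)[C@@H]2CO)ccc1O | target

## Summary

Total steps: 8. Longest linear sequence: 7 (1 → 3 → 5 → 8 → 9 → 10 → 11 → 12).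

Steps most likely to fail:

- **Step 6 (proposed new anodic cyclisation).** Risks are over-oxidation to the arylnaphthalene, phenol dimerisation, and O-trapping of the quinone methide by the amide. Fallback with known chemistry: treat 9 with DDQ in CH2Cl2/MeOH to trap the quinone methide as the C4 methyl ether, then close the ring by acid-mediated Friedel–Crafts cyclisation (TFA or BF3·OEt2, CH2Cl2, −20 °C).
- **Step 5 (lactone aminolysis).** The γ-hydroxy Weinreb amide 9 may relactonise to 8 before or during electrolysis. Fallback: reduce 8 to the 1,4-diol with DIBAL, run the cyclisation and the Pd step at the diol level, and finish with MnO2 oxidation of the allylic alcohol to the enal.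
- **Step 2 (cuprate opening of the phosphonate-activated cyclopropane).** This variant, like the phosphonoacetate annulation in step 1, is less established than the malonate case. Fallback: make the diethyl malonate-derived lactone ester from 1, open it with the same ArMgBr/CuI, remove the ester by Krapcho dealkoxycarbonylation, then reach 8 by LDA aldol with 7 and MsCl/Et3N–DBU dehydration.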